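**Strategy.** Everything rests on building the benzene-1,4-diol ring last, by a Dötz benzannulation that stitches together the terminal alkyne of a finished C20 side chain, one CO ligand and a chromium methoxy(propenyl)carbene. One operation forms three ring C–C bonds and the arene, placing O1 on the CO-derived carbon between the ring carbon that carries chain C1 and the ring carbon that carries the methyl group, with O4 (as OMe) para between two CH positions – the unsymmetrical pattern of the target ring. The precursor is a skipped (1,4-) enyne whose (10R,11R)-diol is masked as an acetonide; its stereocentres come from nerol (asymmetric epoxidation, Payne rearrangement) and its chain from a geraniol-derived C8 sulfone.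

Key step: step 13

Remark: side-chain atoms keep the target numbering throughout (C1 = benzylic CH2, C10/C11 = diol carbons); the enantiomeric purity of the target is that set in step 4; the η6-arene complex 22 is written in SMILES as arene and Cr(CO)3 joined by a dot because SMILES has no hapto bond.

**Step 1**
Reactants: 1 geraniol
Product: 2 tert-butyl{[(2E)-3,7-dimethylocta-2,6-dien-1-yl]oxy}diphenylsilane (geranyl TBDPS ether)
Conditions: TBDPSCl, imidazole, CH2Cl2, 0 °C → rt
Reagents that add atoms: tert-butyl(chloro)diphenylsilane, CC(C)(C)[Si](Cl)(c1ccccc1)c1ccccc1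
Why: Imidazole-promoted silylation of a primary allylic alcohol gives an ether that should survive the oxidant, organolithium, hydride and mild acid used before its removal in step 9.

**Step 2**
Reactants: 2 geranyl TBDPS ether
Product: 3 (2E,6E)-8-[(tert-butyldiphenylsilyl)oxy]-2,6-dimethylocta-2,6-dien-1-ol
Conditions: SeO2 (cat.), salicylic acid (cat.), t-BuOOH, CH2Cl2, rt
Reagents that add atoms: tert-butyl hydroperoxide (oxygen relayed through catalytic SeO2), CC(C)(C)OO
Why: The SeO2/t-BuOOH allylic oxidation (ene reaction, then [2,3]-sigmatropic shift) attacks the more electron-rich terminal alkene and oxidises the methyl group trans to the chain, so the later 6E geometry is fixed while the 2,3-alkene is deactivated by its allylic oxygen.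

**Step 3**
Reactants: 3 (2E,6E)-8-silyloxy-2,6-dimethylocta-2,6-dien-1-ol
Product: 6 tert-butyl{[(2E,6E)-3,7-dimethyl-8-(phenylsulfonyl)octa-2,6-dien-1-yl]oxy}diphenylsilane (C8 allyl sulfone), via allylic mesylate 4 (not isolated), via allylic bromide 5 (not isolated)
Conditions: MsCl, Et3N, THF, −40 °C; LiBr, −40 → 0 °C; then PhSO2Na, DMF, rt
Reagents that add atoms: sodium benzenesulfinate, [Na+].[O-]S(=O)c1ccccc1
Why: One-flask mesylation, bromide exchange and S-alkylation of the sulfinate at the primary allylic carbon (SN2, alkene geometry kept) should give the sulfone without handling the labile bromide.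

**Step 4**
Reactants: 7 nerol
Product: 8 [(2S,3R)-3-methyl-3-(4-methylpent-3-en-1-yl)oxiran-2-yl]methanol ((2S,3R)-2,3-epoxynerol)
Conditions: Ti(OiPr)4 (10 mol%), L-(+)-diethyl tartrate (12 mol%), t-BuOOH, 4 Å MS, CH2Cl2, −20 °C
Reagents that add atoms: tert-butyl hydroperoxide, CC(C)(C)OO
Why: The Katsuki–Sharpless asymmetric epoxidation is selective for the allylic alcohol alkene, and with L-(+)-tartrate the Z-allylic alcohol should give the (2S,3R)-epoxide, which sets the future C11 (R) directly and the future C10 after one inversion.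

**Step 5**
Reactants: 8 (2S,3R)-2,3-epoxynerol
Product: 9 (2R)-6-methyl-2-[(2R)-oxiran-2-yl]hept-5-en-2-ol (terminal epoxide with tertiary alcohol)
Conditions: 0.5 M NaOH, H2O/t-BuOH, rt, to equilibrium
Reagents that add atoms: none
Why: In the Payne rearrangement the C1 alkoxide opens the oxirane at its secondary carbon from the rear, inverting that centre (future C10 becomes R) and leaving the tertiary centre untouched; exchange of the strained cis-trisubstituted oxirane for a monosubstituted one is expected to favour 9, and residual 8 is inert in step 6 and can be recycled.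

**Step 6**
Reactants: 6 C8 allyl sulfone, 9 terminal epoxide
Product: 10 (2E,6E,10R,11R)-1-[(tert-butyldiphenylsilyl)oxy]-3,7,11,15-tetramethyl-8-(phenylsulfonyl)hexadeca-2,6,14-triene-10,11-diol (both C8 epimers)
Conditions: 6, n-BuLi, THF, −78 °C; add 9 pre-treated with n-BuLi (THF, −78 °C), DMPU, −78 → 0 °C; aq. NH4Cl
Reagents that add atoms: none
Why: The lithiated allyl sulfone should attack through its α-carbon at the unsubstituted epoxide carbon (SN2 opening of a terminal epoxide by a sulfonyl carbanion), forming C8–C9 without touching C10 or C11; the new C8 centre forms as both epimers and is erased in step 8.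

**Step 7**
Reactants: 10 diol sulfone
Product: 11 tert-butyl{[(2E,6E)-3,7-dimethyl-8-(phenylsulfonyl)-9-[(4R,5R)-2,2,5-trimethyl-5-(4-methylpent-3-en-1-yl)-1,3-dioxolan-4-yl]nona-2,6-dien-1-yl]oxy}diphenylsilane (acetonide sulfone)
Conditions: 2,2-dimethoxypropane, PPTS (cat.), CH2Cl2, rt
Reagents that add atoms: 2,2-dimethoxypropane, COC(C)(C)OC
Why: Acid-catalysed transketalisation closes the dioxolane on the 1,2-diol, masking it for the hydride, Grignard and oxidation steps and removing the free alkoxide that could otherwise attack the π-allyl intermediate of step 8.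

**Step 8**
Reactants: 11 acetonide sulfone
Product: 12 tert-butyl{[(2E,6E)-3,7-dimethyl-9-[(4R,5R)-2,2,5-trimethyl-5-(4-methylpent-3-en-1-yl)-1,3-dioxolan-4-yl]nona-2,6-dien-1-yl]oxy}diphenylsilane
Conditions: PdCl2(dppp) (5 mol%), LiBHEt3, THF, 0 °C → rt
Reagents that add atoms: none
Why: Palladium-catalysed reductive desulfonylation of an allylic sulfone (ionisation to π-allylpalladium, hydride delivery at the carbon that carried sulfur) with dppp as ligand is the established way to keep the position and E geometry of the trisubstituted alkene in prenyl-type sulfones.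

**Step 9**
Reactants: 12 silyl ether acetonide
Product: 13 (2E,6E)-3,7-dimethyl-9-[(4R,5R)-2,2,5-trimethyl-5-(4-methylpent-3-en-1-yl)-1,3-dioxolan-4-yl]nona-2,6-dien-1-ol
Conditions: TBAF, THF, 0 °C → rt
Reagents that add atoms: none
Why: Fluoride cleaves the Si–O bond while acetonide and alkenes are inert.

**Step 10**
Reactants: 13 allylic alcohol
Product: 15 (4R,5R)-4-[(3E,7E)-9-bromo-3,7-dimethylnona-3,7-dien-1-yl]-2,2,5-trimethyl-5-(4-methylpent-3-en-1-yl)-1,3-dioxolane (allylic bromide), via allylic mesylate 14 (not isolated)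
Conditions: MsCl, Et3N, THF, −40 °C; then LiBr, THF, −40 → 0 °C
Reagents that add atoms: lithium bromide, [Li+].[Br-]
Why: Mesylation followed by bromide displacement in the same flask converts the primary allylic alcohol to the bromide under non-acidic conditions that spare the acetonide and should not scramble the 2E alkene.

**Step 11**
Reactants: 15 allylic bromide
Product: 16 (4R,5R)-4-[(3E,7E)-3,7-dimethylundeca-3,7-dien-10-yn-1-yl]-2,2,5-trimethyl-5-(4-methylpent-3-en-1-yl)-1,3-dioxolane (side-chain 1,4-enyne)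
Conditions: HC≡CMgBr, CuCl (10 mol%), THF, 0 → 40 °C
Reagents that add atoms: ethynylmagnesium bromide, C#C[Mg]Br
Why: Copper-catalysed coupling of an alkynyl Grignard reagent with a primary allylic bromide proceeds mainly by SN2 at the CH2 carbon with retention of the E alkene, the standard entry to skipped enynes from geranyl-type halides.

**Step 12**
Reactants: 17 (E)-1-bromoprop-1-ene, 18 chromium hexacarbonyl
Product: 21 pentacarbonyl[(2E)-1-methoxybut-2-en-1-ylidene]chromium(0), via (E)-prop-1-enyllithium 19 (not isolated), via lithium acylchromate 20 (not isolated)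
Conditions: t-BuLi (2 equiv), Et2O, −78 °C; Cr(CO)6, Et2O, −78 °C → rt; then Me3OBF4, CH2Cl2/H2O, 0 °C
Reagents that add atoms: trimethyloxonium tetrafluoroborate, C[O+](C)C.F[B-](F)(F)F
Why: In the Fischer carbene synthesis, bromine–lithium exchange occurs with retention of the E geometry, the alkenyllithium adds to a CO ligand, and O-methylation of the acyl chromate with Meerwein's salt gives the alkoxycarbene complex.

**Step 13**
Reactants: 16 side-chain 1,4-enyne, 21 chromium methoxy(propenyl)carbene
Product: 23 2-[(2E,6E)-3,7-dimethyl-9-[(4R,5R)-2,2,5-trimethyl-5-(4-methylpent-3-en-1-yl)-1,3-dioxolan-4-yl]nona-2,6-dien-1-yl]-4-methoxy-6-methylphenol, via tricarbonylchromium arene complex 22 (not isolated)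
Conditions: 16 (1 equiv), 21 (1.5 equiv), degassed THF, 50 °C, Ar; then air, Et2O, rt
Reagents that add atoms: none
Why: Thermal loss of a CO ligand from 21 lets the alkyne of 16 coordinate and insert into the Cr=C bond to give a vinylcarbene, CO then inserts to form a chromium-bound dienylketene, and the cyclised dienone tautomerises to the phenol, held as its Cr(CO)3 complex 22 until air removes the metal. This is the Dötz benzannulation of an alkenyl(alkoxy) Fischer carbene with a terminal alkyne, the pairing for which phenol formation is most dependable. The one new ring, the benzene ring, closes by 6π-electrocyclisation of the dienylketene, which makes the bond between the CO-derived carbon and the methyl-bearing propenyl carbon after the two insertions have made the carbene-C–alkyne-CH and alkyne-C–CO bonds. No stereocentre is created, and C10 and C11 sit in the acetonide far from the reacting alkyne, so they should pass unchanged under neutral conditions at 50 °C. The step needs regioselective alkyne insertion, with the unsubstituted alkyne carbon bonding to the carbene carbon so that the chain ends up next to the CO-derived C–OH; the size difference between H and the chain CH2 at a terminal alkyne secures this, the larger group avoiding the CO ligands in the vinylcarbene. The trisubstituted alkenes should not react with the carbene at this temperature, and the nearest alkene is too close to the alkyne for intramolecular cyclopropanation.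

**Step 14**
Reactants: 23 4-methoxyphenol acetonide
Product: 24 2-[(2E,6E)-3,7-dimethyl-9-[(4R,5R)-2,2,5-trimethyl-5-(4-methylpent-3-en-1-yl)-1,3-dioxolan-4-yl]nona-2,6-dien-1-yl]-6-methylcyclohexa-2,5-diene-1,4-dione (quinone acetonide)
Conditions: (NH4)2Ce(NO3)6 (2.2 equiv), MeCN/H2O, 0 °C, 10 min
Reagents that add atoms: water, O
Why: Cerium(IV) removes two electrons from the electron-rich 4-methoxyphenol, water adds at the methoxy-bearing carbon and methanol is expelled (oxidative demethylation to the p-quinone), a reaction expected to be complete within minutes at 0 °C and so faster than any attack on the alkenes or the acetonide.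

**Step 15**
Reactants: 24 quinone acetonide
Product: 26 2-[(2E,6E,10R,11R)-10,11-dihydroxy-3,7,11,15-tetramethylhexadeca-2,6,14-trien-1-yl]-6-methylbenzene-1,4-diol (target), via quinone diol 25 (not isolated)
Conditions: 2 M HCl, THF, rt; then Et2O, aq. Na2S2O4, rt, Ar
Reagents that add atoms: none
Why: Aqueous acid hydrolyses the acetonide while the ring is still a quinone (no phenol is present that could add to the C2=C3 alkene), and dithionite then reduces the quinone to the hydroquinone, neither operation touching C10 or C11.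

**Compound list**

1 | geraniol, (2E)-3,7-dimethylocta-2,6-dien-1-ol | CC(C)=CCC/C(C)=C/CO | starting material
2 | tert-butyl{[(2E)-3,7-dimethylocta-2,6-dien-1-yl]oxy}diphenylsilane | CC(C)=CCC/C(C)=C/CO[Si](c1ccccc1)(c1ccccc1)C(C)(C)C | intermediate
3 | (2E,6E)-8-[(tert-butyldiphenylsilyl)oxy]-2,6-dimethylocta-2,6-dien-1-ol | OC/C(C)=C/CC/C(C)=C/CO[Si](c1ccccc1)(c1ccccc1)C(C)(C)C | intermediate
4 | (2E,6E)-8-[(tert-butyldiphenylsilyl)oxy]-2,6-dimethylocta-2,6-dien-1-yl methanesulfonate | CS(=O)(=O)OC/C(C)=C/CC/C(C)=C/CO[Si](c1ccccc1)(c1ccccc1)C(C)(C)C | intermediate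
5 | {[(2E,6E)-8-bromo-3,7-dimethylocta-2,6-dien-1-yl]oxy}(tert-butyl)diphenylsilane | BrC/C(C)=C/CC/C(C)=C/CO[Si](c1ccccc1)(c1ccccc1)C(C)(C)C | intermediate
6 | tert-butyl{[(2E,6E)-3,7-dimethyl-8-(phenylsulfonyl)octa-2,6-dien-1-yl]oxy}diphenylsilane | O=S(=O)(C/C(C)=C/CC/C(C)=C/CO[Si](c1ccccc1)(c1ccccc1)C(C)(C)C)c1ccccc1 | intermediate
7 | nerol, (2Z)-3,7-dimethylocta-2,6-dien-1-ol | CC(C)=CCC/C(C)=C\CO | starting material
8 | [(2S,3R)-3-methyl-3-(4-methylpent-3-en-1-yl)oxiran-2-yl]methanol | CC(C)=CCC[C@@]1(C)O[C@H]1CO | intermediate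
9 | (2R)-6-methyl-2-[(2R)-oxiran-2-yl]hept-5-en-2-ol | CC(C)=CCC[C@@](C)(O)[C@H]1CO1 | intermediate
10 | (2E,6E,10R,11R)-1-[(tert-butyldiphenylsilyl)oxy]-3,7,11,15-tetramethyl-8-(phenylsulfonyl)hexadeca-2,6,14-triene-10,11-diol, both C8 epimers | CC(C)=CCC[C@@](C)(O)[C@H](O)CC(S(=O)(=O)c1ccccc1)/C(C)=C/CC/C(C)=C/CO[Si](c1ccccc1)(c1ccccc1)C(C)(C)C | intermediate
11 | 10,11-O-isopropylidene derivative of 10, dioxolane (4R,5R), both C8 epimers | CC(C)=CCC[C@@]1(C)OC(C)(C)O[C@@H]1CC(S(=O)(=O)c1ccccc1)/C(C)=C/CC/C(C)=C/CO[Si](c1ccccc1)(c1ccccc1)C(C)(C)C | intermediate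
12 | tert-butyl{[(2E,6E)-3,7-dimethyl-9-[(4R,5R)-2,2,5-trimethyl-5-(4-methylpent-3-en-1-yl)-1,3-dioxolan-4-yl]nona-2,6-dien-1-yl]oxy}diphenylsilane | CC(C)=CCC[C@@]1(C)OC(C)(C)O[C@@H]1CC/C(C)=C/CC/C(C)=C/CO[Si](c1ccccc1)(c1ccccc1)C(C)(C)C | intermediate
13 | (2E,6E)-3,7-dimethyl-9-[(4R,5R)-2,2,5-trimethyl-5-(4-methylpent-3-en-1-yl)-1,3-dioxolan-4-yl]nona-2,6-dien-1-ol | CC(C)=CCC[C@@]1(C)OC(C)(C)O[C@@H]1CC/C(C)=C/CC/C(C)=C/CO | intermediate
14 | methanesulfonate of 13 | CC(C)=CCC[C@@]1(C)OC(C)(C)O[C@@H]1CC/C(C)=C/CC/C(C)=C/COS(C)(=O)=O | intermediate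
15 | (4R,5R)-4-[(3E,7E)-9-bromo-3,7-dimethylnona-3,7-dien-1-yl]-2,2,5-trimethyl-5-(4-methylpent-3-en-1-yl)-1,3-dioxolane | CC(C)=CCC[C@@]1(C)OC(C)(C)O[C@@H]1CC/C(C)=C/CC/C(C)=C/CBr | intermediate
16 | (4R,5R)-4-[(3E,7E)-3,7-dimethylundeca-3,7-dien-10-yn-1-yl]-2,2,5-trimethyl-5-(4-methylpent-3-en-1-yl)-1,3-dioxolane | CC(C)=CCC[C@@]1(C)OC(C)(C)O[C@@H]1CC/C(C)=C/CC/C(C)=C/CC#C | intermediate
17 | (E)-1-bromoprop-1-ene | C/C=C/Br | starting material
18 | chromium hexacarbonyl | O=C=[Cr](=C=O)(=C=O)(=C=O)(=C=O)=C=O | starting material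
19 | (E)-prop-1-enyllithium | C/C=C/[Li] | intermediate
20 | lithium pentacarbonyl[(2E)-1-oxidobut-2-en-1-ylidene]chromate (acyl chromate) | C/C=C/C([O-])=[Cr](=C=O)(=C=O)(=C=O)(=C=O)=C=O.[Li+] | intermediate
21 | pentacarbonyl[(2E)-1-methoxybut-2-en-1-ylidene]chromium(0) | C/C=C/C(OC)=[Cr](=C=O)(=C=O)(=C=O)(=C=O)=C=O | intermediate
22 | tricarbonyl(η6-arene)chromium complex of phenol 23 | CC(C)=CCC[C@@]1(C)OC(C)(C)O[C@@H]1CC/C(C)=C/CC/C(C)=C/Cc1cc(OC)cc(C)c1O.O=C=[Cr](=C=O)=C=O | intermediate
23 | 2-[(2E,6E)-3,7-dimethyl-9-[(4R,5R)-2,2,5-trimethyl-5-(4-methylpent-3-en-1-yl)-1,3-dioxolan-4-yl]nona-2,6-dien-1-yl]-4-methoxy-6-methylphenol | CC(C)=CCC[C@@]1(C)OC(C)(C)O[C@@H]1CC/C(C)=C/CC/C(C)=C/Cc1cc(OC)cc(C)c1O | intermediate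
24 | 2-[(2E,6E)-3,7-dimethyl-9-[(4R,5R)-2,2,5-trimethyl-5-(4-methylpent-3-en-1-yl)-1,3-dioxolan-4-yl]nona-2,6-dien-1-yl]-6-methylcyclohexa-2,5-diene-1,4-dione | CC(C)=CCC[C@@]1(C)OC(C)(C)O[C@@H]1CC/C(C)=C/CC/C(C)=C/CC1=CC(=O)C=C(C)C1=O | intermediate
25 | 2-[(2E,6E,10R,11R)-10,11-dihydroxy-3,7,11,15-tetramethylhexadeca-2,6,14-trien-1-yl]-6-methylcyclohexa-2,5-diene-1,4-dione | CC(C)=CCC[C@@](C)(O)[C@H](O)CC/C(C)=C/CC/C(C)=C/CC1=CC(=O)C=C(C)C1=O | intermediate
26 | 2-[(2E,6E,10R,11R)-10,11-dihydroxy-3,7,11,15-tetramethylhexadeca-2,6,14-trien-1-yl]-6-methylbenzene-1,4-diol | CC(C)=CCC[C@@](C)(O)[C@H](O)CC/C(C)=C/CC/C(C)=C/Cc1cc(O)cc(C)c1O | target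

**Totals.** Total step count: 15. Longest linear sequence: 12 steps (geraniol through steps 1, 2, 3, 6, 7, 8, 9, 10, 11, 13, 14, 15).

**Steps most likely to fail**

Step 13. The vinylcarbene or dienylketene intermediates may be diverted into cyclobutenone, furan or two-alkyne products, the alkyne may oligomerise, or the arene may be released incompletely from chromium, any of which would lower the recovery of phenol. The fallback sets out from bromide 15 and comes back at quinone 24. Commercial 4-methoxy-2-methylphenol would be brominated ortho to the hydroxyl (NBS, MeCN, 0 °C) to 2-bromo-4-methoxy-6-methylphenol F1 and O-methylated (MeI, K2CO3, acetone) to 1-bromo-2,5-dimethoxy-3-methylbenzene F2. Bromine–lithium exchange (n-BuLi, THF, −78 °C), transmetalation with CuBr·SMe2 and SN2 allylation with 15 should give the 1,4-dimethoxyarene F3, which CAN (MeCN/H2O, 0 °C) oxidises to 24.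

Step 6. The stabilised allylic anion may open the epoxide too slowly, so that the neighbouring lithium alkoxide migrates the epoxide back inward or the anion decays on warming. The fallback sets out from 9 and comes back at 10. The tertiary hydroxyl would be silylated (TMSCl, imidazole, DMF) to trimethyl{[(2R)-6-methyl-2-[(2R)-oxiran-2-yl]hept-5-en-2-yl]oxy}silane F4. This O-protected epoxide would then be opened by lithiated 6 under Lewis-acid activation (BF3·OEt2, THF, −78 °C), where no alkoxide is present. A mildly acidic work-up removes the silyl group and delivers 10.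

Step 5. The epoxide migration may stop at an unfavourable equilibrium, or hydroxide may hydrolyse the terminal epoxide on long exposure. The fallback sets out from 8 and comes back at 9. Thiophenol in aqueous NaOH/t-BuOH at reflux would trap the terminal epoxide irreversibly as it forms, giving (2S,3R)-3,7-dimethyl-1-(phenylsulfanyl)oct-6-ene-2,3-diol F5. S-Methylation (Me3OBF4, CH2Cl2) gives the methyl(phenyl)sulfonium tetrafluoroborate F6. NaH in THF at 0 °C then closes the C10 alkoxide onto C9 with loss of the sulfide, under aprotic conditions in which back-migration should be slow, to give 9.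

**Further compounds**

F1 | step 13 | 2-bromo-4-methoxy-6-methylphenol | Cc1cc(OC)cc(Br)c1O
F2 | step 13 | 1-bromo-2,5-dimethoxy-3-methylbenzene | COc1cc(C)c(OC)c(Br)c1
F3 | step 13 | (4R,5R)-4-[(3E,7E)-9-(2,5-dimethoxy-3-methylphenyl)-3,7-dimethylnona-3,7-dien-1-yl]-2,2,5-trimethyl-5-(4-methylpent-3-en-1-yl)-1,3-dioxolane | CC(C)=CCC[C@@]1(C)OC(C)(C)O[C@@H]1CC/C(C)=C/CC/C(C)=C/Cc1cc(OC)cc(C)c1OC
F4 | step 6 | trimethyl{[(2R)-6-methyl-2-[(2R)-oxiran-2-yl]hept-5-en-2-yl]oxy}silane | CC(C)=CCC[C@@](C)(O[Si](C)(C)C)[C@H]1CO1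
F5 | step 5 | (2S,3R)-3,7-dimethyl-1-(phenylsulfanyl)oct-6-ene-2,3-diol | CC(C)=CCC[C@@](C)(O)[C@H](O)CSc1ccccc1
F6 | step 5 | [(2S,3R)-2,3-dihydroxy-3,7-dimethyloct-6-en-1-yl](methyl)phenylsulfonium tetrafluoroborate | CC(C)=CCC[C@@](C)(O)[C@H](O)C[S+](C)c1ccccc1.F[B-](F)(F)F
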